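**Retrosynthetic overview**
1. The tertiary alcohol and the pentanoic acid are released together at the end by opening a spiro-ε-lactone; the enamide C–N bond comes from copper-catalysed coupling of an α-iodoenone with the primary enamide of the side chain (two zirconium-catalysed methylaluminations of a C6 1-alkene, then oxidation/Wittig).
2. The ε-lactone comes from a Baeyer–Villiger ring expansion (six → seven) of a spiro[5.5] hydroxy-enedione: the spiro carbon migrates to oxygen with retention, so this 1,2-shift makes the tertiary C–O bond and the five-carbon acid chain at once.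
3. The cis-aldol hydroxyl and both ring stereocentres come from desymmetrisation of an achiral spiro[5.5]dienedione by peroxide delivery tethered to the ring-B ketone (new step).
4. The spirodienedione comes from an oxidative dearomatising semipinacol ring expansion (five → six) of a p-hydroxyaryl cyclopentanol, made from a bromophenol and a cyclic C5 ketone.
5. Ring order: the arene becomes carbocyclic ring A at the moment cyclohexanone ring B is formed by the first shift; ring B is then expanded to the lactone, which is opened last.

Assumption: operations run in one flask with a single work-up count as one step; whichever antipode of TRIP (3,3'-bis(2,4,6-triisopropylphenyl)-1,1'-binaphthyl-2,2'-diyl hydrogen phosphate) delivers the drawn enantiomer is taken, while the zirconocene antipode named ((+)-(NMI)2ZrCl2 = (+)-bis(1-neomenthylindenyl)zirconium dichloride) is the one expected to give the drawn configurations, and both choices are confirmed on the first run.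

**Step 1**
Reactants: 1 4-bromophenol; 2 cyclopentanone
Product: 4 4-(1-hydroxycyclopentyl)phenol, via lithium 4-lithiophenoxide 3 (not isolated)
Conditions: n-BuLi (2.2 equiv), THF, −78 → 0 °C; then 2, −78 °C → rt; cold aq. NH4Cl
Reagents that add atoms: none
Why: Bromine–lithium exchange on the lithium phenoxide gives a C,O-dianion whose aryl carbon adds to the ketone (organolithium 1,2-addition); no stereocentre is formed and the acid-labile p-hydroxybenzylic alcohol is worked up cold and kept off acidic silica.

**Step 2**
Reactants: 4 4-(1-hydroxycyclopentyl)phenol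
Product: 5 spiro[5.5]undeca-7,10-diene-1,9-dione
Conditions: PhI(OAc)2 (1.1 equiv), (CF3)2CHOH, 0 °C, 10 min
Reagents that add atoms: none
Why: The trivalent iodine reagent oxidises the phenol so that the para carbon becomes cationic, and a ring CH2 of the adjacent carbinol migrates to it while the carbinol becomes a ketone (oxidative dearomatising semipinacol ring expansion, a reaction type with precedent for p-hydroxyaryl carbinols); this turns the cyclopentanol into cyclohexanone ring B and the arene into dienone ring A, and the product is achiral.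

**Step 3**
Reactants: 5 spiro[5.5]undeca-7,10-diene-1,9-dione
Product: 8 (6R,11S)-11-hydroxyspiro[5.5]undec-7-ene-1,9-dione, via ketone perhydrate 6 (not isolated), via 1,11-epidioxy hemiketal 7 (not isolated)
Conditions: 35% aq. H2O2 (1.5 equiv), TRIP (10 mol%, the enantiomer that delivers 6R,11S), CHCl3, −20 °C; then PPh3 (2 equiv), 0 °C → rt
Reagents that add atoms: hydrogen peroxide, OO
Why: Proposed new method: H2O2 adds reversibly to the saturated ring-B ketone (more electrophilic than the dienone carbonyl) to give perhydrate 6, and the chiral phosphoric acid, hydrogen-bonded to the OOH group and to the dienone carbonyl, steers a 5-exo-trig peroxy-Michael closure onto one of the two enantiotopic enone β-carbons, so the tether forces the new C–O bond cis to the ring-B carbonyl carbon while the catalyst fixes the configuration of C11 and of spiro carbon C6 in the same event, after which PPh3 cleaves the O–O bond of 7 to release the aldol; the closest known reactions are the chiral-phosphoric-acid acetalisation/oxa-Michael desymmetrisation of p-peroxyquinols and hydroperoxide conjugate additions that give 1,2-dioxolanes.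

**Step 4**
Reactants: 8 (6R,11S)-11-hydroxyspiro[5.5]undec-7-ene-1,9-dione
Product: 9 (5S,6R)-5-hydroxy-7-oxaspiro[5.6]dodec-1-ene-3,8-dione
Conditions: m-CPBA (1.5 equiv), CH2Cl2, 0 °C → rt
Reagents that add atoms: m-chloroperbenzoic acid, OOC(=O)c1cccc(Cl)c1
Why: Baeyer–Villiger ring expansion: the peracid adds to the saturated ketone and the more substituted (quaternary spiro) carbon migrates to oxygen with retention, so the cyclohexanone becomes an ε-lactone whose C–O bond is the future tertiary alcohol, cis to the C5 hydroxyl; the electron-poor enone is not epoxidised.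

**Step 5**
Reactants: 9 (5S,6R)-5-hydroxy-7-oxaspiro[5.6]dodec-1-ene-3,8-dione
Product: 10 (5S,6R)-5-hydroxy-2-iodo-7-oxaspiro[5.6]dodec-1-ene-3,8-dione
Conditions: I2 (2 equiv), pyridine/CH2Cl2 (1:1), 0 °C → rt
Reagents that add atoms: iodine, II
Why: Johnson α-iodination of the enone (reversible pyridine conjugate addition, iodination of the enolate, elimination of pyridine) puts iodine on the only enone α-carbon; the stereocentres, the lactone and the free hydroxyl are untouched.

**Step 6**
Reactants: 11 4-methylpent-1-ene; 12 vinyl bromide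
Product: 15 (4S)-4,6-dimethylhept-1-ene, via [(2S)-2,4-dimethylpentyl]dimethylalane 13 (not isolated), via [(2S)-2,4-dimethylpentyl]zinc triflate 14 (not isolated)
Conditions: Me3Al (2 equiv), (+)-(NMI)2ZrCl2 (3 mol%), (MeAlO)n (1 equiv), CH2Cl2, 0 °C → rt; evaporate; Zn(OTf)2 (1 equiv), DMF, 70 °C; PdCl2(DPEphos) (3 mol%), i-Bu2AlH (6 mol%), 12, rt
Reagents that add atoms: trimethylaluminium, C[Al](C)C
Why: Zirconium-catalysed asymmetric carboalumination (ZACA) adds Me–Al across the terminal alkene with the chiral zirconocene choosing the alkene face (the (+)-catalyst gives the (S)-2-methylalkyl alane), and transmetalation to zinc followed by palladium-catalysed Negishi coupling with vinyl bromide homologates the chain without touching the new stereocentre.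

**Step 7**
Reactants: 15 (4S)-4,6-dimethylhept-1-ene
Product: 17 (2S,4S)-2,4,6-trimethylheptan-1-ol, via dimethyl[(2S,4S)-2,4,6-trimethylheptyl]alane 16 (not isolated)
Conditions: Me3Al (2 equiv), (+)-(NMI)2ZrCl2 (3 mol%), (MeAlO)n (1 equiv), CH2Cl2, 0 °C → rt; then O2, 0 °C → rt; 3 M HCl; chromatography
Reagents that add atoms: trimethylaluminium, C[Al](C)C; dioxygen, O=O
Why: A second ZACA with the same catalyst antipode sets the new methyl centre under catalyst control to give the syn-(2S,4S) array (the minor enantiomer from step 6 ends up mainly in the separable anti diastereomer, which raises the optical purity), and O2 oxidises the C–Al bond to the primary alcohol with retention.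

**Step 8**
Reactants: 17 (2S,4S)-2,4,6-trimethylheptan-1-ol
Product: 19 (2E,4S,6S)-4,6,8-trimethylnon-2-enamide, via (2S,4S)-2,4,6-trimethylheptanal 18 (not isolated)
Conditions: PhI(OAc)2 (1.1 equiv), TEMPO (10 mol%), CH2Cl2, rt; then Ph3P=CHCONH2 (2.5 equiv), rt → 40 °C
Reagents that add atoms: (carbamoylmethylene)triphenylphosphorane, NC(=O)C=P(c1ccccc1)(c1ccccc1)c1ccccc1
Why: Oxoammonium (TEMPO/PhI(OAc)2) oxidation gives the α-branched aldehyde without epimerisation and the stabilised amide ylide traps it in the same flask in an E-selective Wittig olefination, giving the primary enamide directly.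

**Step 9**
Reactants: 10 (5S,6R)-5-hydroxy-2-iodo-7-oxaspiro[5.6]dodec-1-ene-3,8-dione; 19 (2E,4S,6S)-4,6,8-trimethylnon-2-enamide
Product: 20 (2E,4S,6S)-N-[(5S,6R)-5-hydroxy-3,8-dioxo-7-oxaspiro[5.6]dodec-1-en-2-yl]-4,6,8-trimethylnon-2-enamide
Conditions: CuI (10 mol%), MeNHCH2CH2NHMe (20 mol%), Cs2CO3 (1.5 equiv), THF, 50 °C
Reagents that add atoms: none
Why: Copper-catalysed Goldberg-type amidation of the activated vinyl iodide with the primary amide forms the enamide C–N bond at the enone α-carbon; the lactone keeps the tertiary alcohol and the acid masked and no stereocentre takes part.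

**Step 10**
Reactants: 20 (2E,4S,6S)-N-[(5S,6R)-5-hydroxy-3,8-dioxo-7-oxaspiro[5.6]dodec-1-en-2-yl]-4,6,8-trimethylnon-2-enamide
Product: 21 Salternamide E
Conditions: LiOH (2.5 equiv), THF/H2O (3:1), 0 °C; then 1 M HCl to pH 4
Reagents that add atoms: lithium hydroxide, [Li+].[OH-]
Why: Saponification of the strained ε-lactone by acyl–oxygen cleavage releases the tertiary alcohol with its configuration intact and the pentanoic acid; under these conditions the enamide N–H is deprotonated first, which disfavours enolate formation and β-elimination of the C5 hydroxyl.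

**Compound list**
1 | 4-bromophenol | Oc1ccc(Br)cc1 | starting material
2 | cyclopentanone | O=C1CCCC1 | starting material
3 | lithium 4-lithiophenoxide | [Li]Oc1ccc([Li])cc1 | intermediate (not isolated)
4 | 4-(1-hydroxycyclopentyl)phenol | Oc1ccc(cc1)C1(O)CCCC1 | intermediate
5 | spiro[5.5]undeca-7,10-diene-1,9-dione (achiral; ring A = cyclohexa-2,5-dienone, ring B = cyclohexanone with C=O next to the spiro carbon) | O=C1C=CC2(C=C1)CCCCC2=O | intermediate
6 | 1-hydroperoxy-1-hydroxyspiro[5.5]undeca-7,10-dien-9-one (ketone perhydrate; hemiketal carbon labile, racemic) | OOC1(O)CCCCC12C=CC(=O)C=C2 | intermediate (not isolated)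
7 | (6R,11S)-1,11-epidioxy-1-hydroxyspiro[5.5]undec-7-en-9-one (cyclic peroxyhemiketal; C1 epimers not distinguished) | O=C1C=C[C@]2(CCCCC2(O)OO3)[C@@H]3C1 | intermediate (not isolated)
8 | (6R,11S)-11-hydroxyspiro[5.5]undec-7-ene-1,9-dione (OH cis to the ring-B carbonyl carbon) | O=C1C=C[C@]2(CCCCC2=O)[C@@H](O)C1 | intermediate
9 | (5S,6R)-5-hydroxy-7-oxaspiro[5.6]dodec-1-ene-3,8-dione (OH cis to the lactone oxygen) | O=C1C=C[C@]2(CCCCC(=O)O2)[C@@H](O)C1 | intermediate
10 | (5S,6R)-5-hydroxy-2-iodo-7-oxaspiro[5.6]dodec-1-ene-3,8-dione | IC1=C[C@]2(CCCCC(=O)O2)[C@@H](O)CC1=O | intermediate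
11 | 4-methylpent-1-ene | CC(C)CC=C | starting material
12 | vinyl bromide | C=CBr | starting material
13 | [(2S)-2,4-dimethylpentyl]dimethylalane | CC(C)C[C@H](C)C[Al](C)C | intermediate (not isolated)
14 | [(2S)-2,4-dimethylpentyl]zinc trifluoromethanesulfonate | CC(C)C[C@H](C)C[Zn]OS(=O)(=O)C(F)(F)F | intermediate (not isolated)
15 | (4S)-4,6-dimethylhept-1-ene | CC(C)C[C@H](C)CC=C | intermediate
16 | dimethyl[(2S,4S)-2,4,6-trimethylheptyl]alane | CC(C)C[C@H](C)C[C@H](C)C[Al](C)C | intermediate (not isolated)
17 | (2S,4S)-2,4,6-trimethylheptan-1-ol | CC(C)C[C@H](C)C[C@H](C)CO | intermediate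
18 | (2S,4S)-2,4,6-trimethylheptanal | CC(C)C[C@H](C)C[C@H](C)C=O | intermediate (not isolated)
19 | (2E,4S,6S)-4,6,8-trimethylnon-2-enamide | CC(C)C[C@H](C)C[C@H](C)/C=C/C(N)=O | intermediate
20 | (2E,4S,6S)-N-[(5S,6R)-5-hydroxy-3,8-dioxo-7-oxaspiro[5.6]dodec-1-en-2-yl]-4,6,8-trimethylnon-2-enamide | CC(C)C[C@H](C)C[C@H](C)/C=C/C(=O)NC1=C[C@]2(CCCCC(=O)O2)[C@@H](O)CC1=O | intermediate
21 | Salternamide E, 5-[(1R,6S)-1,6-dihydroxy-4-oxo-3-{[(2E,4S,6S)-4,6,8-trimethylnon-2-enoyl]amino}cyclohex-2-en-1-yl]pentanoic acid | CC(C)C[C@H](C)C[C@H](C)/C=C/C(=O)NC1=C[C@](O)(CCCCC(=O)O)[C@@H](O)CC1=O | target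

**Totals**
Total step count: 10. Longest linear sequence: 7 steps (steps 1, 2, 3, 4, 5, 9, 10); the side chain takes 3 steps (6, 7, 8) before the union.

**Three steps most likely to fail**

Step 3 (the new ketone-tethered peroxide desymmetrisation). Possible failures are low enantioselectivity, Baeyer–Villiger reaction of the perhydrate, or no ring closure. The fallback uses known chemistry, sets out from 5 and comes back at 8. A ligand-controlled copper–boryl conjugate addition to the cyclic enone (CuCl 5 mol%, Josiphos 6 mol% as the enantiomer required for 11S, NaOt-Bu 10 mol%, B2pin2, MeOH, THF, −20 °C) gives (6S,11S)-11-(4,4,5,5-tetramethyl-1,3,2-dioxaborolan-2-yl)spiro[5.5]undec-7-ene-1,9-dione F1. Oxidation with NaBO3·4H2O in THF/H2O at 0 °C then converts the C–B bond into C–OH with retention to give 8. Here the ligand sets the carbinol carbon, while the choice of arm (boron anti to the ring-B CH2, cis to the flat acyl carbon) rests on substrate bias; any trans isomer is removed by chromatography.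

Step 4 (Baeyer–Villiger on 8). The ketone is hindered by the quaternary carbon, and the carbon that must migrate carries a β-hydroxyl, so CH2 migration, a sluggish reaction, or enone epoxidation with stronger peracids are possible. The fallback inverts the order of ring expansion and hydroxylation, sets out from 5 and comes back at 9. m-CPBA on symmetric 5, where the unhindered, doubly allylic quaternary carbon migrates, gives achiral 7-oxaspiro[5.6]dodeca-1,4-diene-3,8-dione F2. The same copper–boryl addition (Josiphos of the appropriate hand), now directed to the face of the lactone oxygen (anti to the CH2 chain), gives (5S,6S)-5-(4,4,5,5-tetramethyl-1,3,2-dioxaborolan-2-yl)-7-oxaspiro[5.6]dodec-1-ene-3,8-dione F3. F3 is oxidised in the same flask with NaBO3·4H2O at 0 °C, before boron–oxygen elimination can set in, to give 9.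

Step 9 (copper amidation of 10). Cs2CO3 at 50 °C may dehydrate the β-hydroxy ketone (E1cB) or engage the free hydroxyl before C–N coupling. The fallback masks the aldol hydroxyl, sets out from 10 and comes back at 20. TESCl and imidazole in DMF at 0 °C give (5S,6R)-2-iodo-5-[(triethylsilyl)oxy]-7-oxaspiro[5.6]dodec-1-ene-3,8-dione F4. Coupling with 19 (CuI/MeNHCH2CH2NHMe/Cs2CO3, or Pd2(dba)3/Xantphos) gives (2E,4S,6S)-N-{(5S,6R)-3,8-dioxo-5-[(triethylsilyl)oxy]-7-oxaspiro[5.6]dodec-1-en-2-yl}-4,6,8-trimethylnon-2-enamide F5. HF·pyridine in THF at 0 °C removes the silyl group to give 20.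

**Further compounds**
F1 | step 3 | (6S,11S)-11-(4,4,5,5-tetramethyl-1,3,2-dioxaborolan-2-yl)spiro[5.5]undec-7-ene-1,9-dione | O=C1C=C[C@]2(CCCCC2=O)[C@@H](B3OC(C)(C)C(C)(C)O3)C1
F2 | step 4 | 7-oxaspiro[5.6]dodeca-1,4-diene-3,8-dione | O=C1C=CC2(C=C1)CCCCC(=O)O2
F3 | step 4 | (5S,6S)-5-(4,4,5,5-tetramethyl-1,3,2-dioxaborolan-2-yl)-7-oxaspiro[5.6]dodec-1-ene-3,8-dione | O=C1C=C[C@]2(CCCCC(=O)O2)[C@@H](B3OC(C)(C)C(C)(C)O3)C1
F4 | step 9 | (5S,6R)-2-iodo-5-[(triethylsilyl)oxy]-7-oxaspiro[5.6]dodec-1-ene-3,8-dione | IC1=C[C@]2(CCCCC(=O)O2)[C@@H](O[Si](CC)(CC)CC)CC1=O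
F5 | step 9 | (2E,4S,6S)-N-{(5S,6R)-3,8-dioxo-5-[(triethylsilyl)oxy]-7-oxaspiro[5.6]dodec-1-en-2-yl}-4,6,8-trimethylnon-2-enamide | CC(C)C[C@H](C)C[C@H](C)/C=C/C(=O)NC1=C[C@]2(CCCCC(=O)O2)[C@@H](O[Si](CC)(CC)CC)CC1=O
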